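**Strategy.** The 27-membered ring (ring oxygen plus C1–C26, numbered from the lactone carbonyl) is opened at C12–C13, inside the unbranched C2–C25 polymethylene span. The key step exploits the fact that C12 and C13 are plain methylenes, ten and thirteen CH2 groups away from the ester C1(=O)–O and free of stereocenters. The bond is therefore made as a C12=C13 alkene by ring-closing olefin metathesis and saturated in the same vessel by the ruthenium residues under H2, so one operation turns an acyclic ester into the target. The precursor is pentadec-14-en-1-yl tridec-12-enoate, a diene ester assembled from two ω-unsaturated fatty acids; ethene is the only carbon lost.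

Key step: step 3

Assumption: pentadec-14-enoic acid and tridec-12-enoic acid are taken as purchasable ω-unsaturated fatty acids (catalogue lipid standards); the target has no stereocenter.

Step 1
Reactants: 1 pentadec-14-enoic acid
Product: 2 pentadec-14-en-1-ol
Conditions: LiAlH4 (1.5 equiv), THF, 0 °C to reflux; then H2O, aq NaOH
Reagents that add atoms: none
Why: Lithium aluminium hydride reduction of a carboxylic acid to the primary alcohol; the isolated terminal alkene is inert to LiAlH4 in THF and no stereocenter is involved.

Step 2
Reactants: 2 pentadec-14-en-1-ol; 3 tridec-12-enoic acid
Product: 4 pentadec-14-en-1-yl tridec-12-enoate
Conditions: DCC (1.1 equiv), DMAP (10 mol %), CH2Cl2, 0 °C to rt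
Reagents that add atoms: none
Why: Steglich esterification, in which DCC turns the acid into an O-acylisourea and DMAP relays the acyl group to the unhindered primary alcohol; both terminal alkenes are untouched and no stereocenter is formed.

Step 3
Reactants: 4 pentadec-14-en-1-yl tridec-12-enoate
Product: 6 26-hexacosanolide (oxacycloheptacosan-2-one), via (E/Z)-hexacos-12-en-26-olide 5 (not isolated)
Conditions: first-generation Grubbs catalyst RuCl2(=CHPh)(PCy3)2 (5 mol %, two portions), ClCH2CH2Cl (2 mM, 4 added slowly), 45 °C, argon sparge; then H2 (7 bar), 70 °C, same vessel
Reagents that add atoms: none
Why: The ruthenium benzylidene is exchanged for an alkylidene at one terminal alkene of 4, which adds to the other terminal alkene in a [2+2] cycloaddition; cycloreversion of the ruthenacyclobutane expels ethene and leaves the C12=C13 bond, and under H2 the ruthenium residues become a ruthenium hydride that saturates this one alkene. The closest known reaction types are ring-closing olefin metathesis of ω-alkenyl ω-alkenoates to large musk-type lactones and tandem metathesis–hydrogenation with a single ruthenium charge. One ring is closed, the 27-membered lactone ring, by macrocyclisation between two terminal alkenes with loss of ethene, so no small-ring closure mode applies. No stereocenter is formed, and the E/Z ratio of 5 is irrelevant because the alkene is erased in the same vessel. The step needs ring closure over acyclic diene metathesis oligomerisation and no migration of a terminal alkene before closure; the first is secured by high dilution, slow addition and ethene removal (oligomers can back-bite to the strain-free ring), the second by the low isomerisation activity of the first-generation catalyst before H2 is admitted. Both alkenes are unhindered monosubstituted termini lying ten and thirteen methylenes from the ester, so no chelate between the ester carbonyl and the ruthenium alkylidene can stall the cycle.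

**Compound list**
1 | pentadec-14-enoic acid | C=CCCCCCCCCCCCCC(=O)O | starting material
2 | pentadec-14-en-1-ol | C=CCCCCCCCCCCCCCO | intermediate
3 | tridec-12-enoic acid | C=CCCCCCCCCCCC(=O)O | starting material
4 | pentadec-14-en-1-yl tridec-12-enoate | C=CCCCCCCCCCCC(=O)OCCCCCCCCCCCCCC=C | intermediate
5 | (E/Z)-hexacos-12-en-26-olide (oxacycloheptacos-13-en-2-one, mixture of alkene isomers, not isolated) | O=C1CCCCCCCCCCC=CCCCCCCCCCCCCCO1 | intermediate
6 | 26-hexacosanolide (oxacycloheptacosan-2-one) | O=C1CCCCCCCCCCCCCCCCCCCCCCCCCO1 | target

Total step count: 3. Longest linear sequence: 3 steps (1 → 2 → 4 → 6).

**Steps most likely to fail**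

Step 3. Intermolecular metathesis may outrun ring closure if the stationary concentration of 4 is not kept low. Ruthenium-hydride-mediated migration of a terminal double bond before closure would also give ring-contracted lactones after hydrogenation. The fallback sets out from 4. Ozonolysis (O3, CH2Cl2, −78 °C; then PPh3) should give the dialdehyde 14-oxotetradecyl 12-oxododecanoate F1. Intramolecular McMurry coupling (TiCl3(DME)1.5, zinc–copper couple, DME, reflux, F1 added by syringe pump) should form the same C12=C13 bond by reductive carbonyl coupling on the titanium surface. The aldehydes should couple much faster than the ester is attacked, and no alkene migration is possible. The fallback comes back to the route at 5, which is then isolated and hydrogenated (H2, palladium on carbon, EtOAc, rt) to 6.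

Step 2. The O-acylisourea may rearrange to the unreactive N-acylurea, and traces of urea and DMAP carried into the waxy ester could deactivate the ruthenium catalyst of step 3. The fallback sets out from 3. Fischer esterification (MeOH, cat. H2SO4, reflux) should give methyl tridec-12-enoate F2. Transesterification with 2 (immobilised Candida antarctica lipase B, 60 °C, reduced pressure to remove methanol) should then give the wax-type ester without any activating reagent. The fallback comes back to the route at 4.

Step 1. The lithium carboxylate may precipitate from THF and stall the reduction, and the waxy alcohol may be held back in the aluminium hydroxide cake on work-up. The fallback sets out from 1. Activation with ethyl chloroformate and Et3N (THF, 0 °C) should give pentadec-14-enoic ethyl carbonic anhydride F3. Reduction with NaBH4 (THF/H2O, 0 °C), which leaves the alkene alone, comes back to the route at 2.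

**Further compounds**
F1 | step 3 | 14-oxotetradecyl 12-oxododecanoate | O=CCCCCCCCCCCC(=O)OCCCCCCCCCCCCCC=O
F2 | step 2 | methyl tridec-12-enoate | C=CCCCCCCCCCCC(=O)OC
F3 | step 1 | pentadec-14-enoic ethyl carbonic anhydride | C=CCCCCCCCCCCCCC(=O)OC(=O)OCC
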